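Ring A of the target is numbered C1 (OMe), C2 (prenyl), C3 (OH), C4 (prenyl), C5 (OH), C6 (benzoyl). The route disconnects this ring at C3–C4 and C5–C6 into a 3-methoxy-4-prenylcyclobutenone (C6, C1, C2, C3) and a prenylated triisopropylsiloxyalkyne (C4, C5). One thermal operation builds the whole benzene ring. It exploits the C3 hydroxyl flanked by the prenylated carbons C2 and C4, with oxygens on both meta carbons C1 and C5. The three oxygens emerge differentiated as OH, OMe and OTIPS, and C6–H stays free. Both precursors carry their prenyl group from the start. Directed lithiation and benzoylation at C6, then deprotection, finish the route.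

Key step: step 5

Assumption: methoxyacetylene 3 is not treated as a catalogue chemical and is made in step 1; cyclobutenone 7 is used as the racemate because its only stereocentre becomes aromatic C2 in step 5.

Step 1
Reactants: 1 chloroacetaldehyde dimethyl acetal (2-chloro-1,1-dimethoxyethane)
Product: 3 methoxyacetylene (methoxyethyne), via sodium methoxyacetylide 2 (not isolated)
Conditions: NaNH2 (3.2 equiv), liq. NH3, −33 °C; NH3 evaporated; sat. aq. NaCl, −70 → 20 °C; distilled into cold Et2O and used as a titrated solution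
Reagents that add atoms: none
Why: Twofold base-induced elimination (loss of methanol, then of HCl) gives the sodium alkynyl ether, the standard preparation of alkoxyacetylenes from chloroacetals, and the aqueous quench releases the volatile alkyne.

Step 2
Reactants: 4 5-methylhex-4-enoic acid
Product: 5 5-methylhex-4-enoyl chloride
Conditions: (COCl)2, DMF (cat.), CH2Cl2, 0 → 20 °C; volatiles removed, used crude
Reagents that add atoms: oxalyl chloride, O=C(Cl)C(=O)Cl
Why: Acid chloride formation through Vilsmeier-type activation runs cold and without added Lewis acid, so the trisubstituted alkene should be left untouched.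

Step 3
Reactants: 5 5-methylhex-4-enoyl chloride; 3 methoxyacetylene
Product: 7 racemic 3-methoxy-4-(3-methylbut-2-enyl)cyclobut-2-en-1-one, via prenylketene 6 (not isolated)
Conditions: Et3N (1.2 equiv), 3 (3 equiv), Et2O, 0 → 20 °C, slow addition of 5; chromatography on Et3N-deactivated silica
Reagents that add atoms: none
Why: Dehydrochlorination gives the aldoketene, which is trapped by the excess ynol ether in a thermal ketene–alkoxyalkyne [2+2] cycloaddition in which the ketene carbonyl carbon bonds to the unsubstituted nucleophilic alkyne carbon, placing OMe at C3 and prenyl at C4; the C4 stereocentre forms racemic and is erased in step 5.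

Step 4
Reactants: 8 ethyl 4-methylpent-3-enoate; 9 triisopropylsilyl trifluoromethanesulfonate
Product: 12 triisopropyl[(5-methylhex-4-en-1-yn-1-yl)oxy]silane, via lithium dibromoenolate 10 (not isolated), via lithium ynolate 11 (not isolated)
Conditions: CH2Br2, lithium 2,2,6,6-tetramethylpiperidide, THF, −78 °C; 8; LiN(SiMe3)2; n-BuLi, −78 → 20 °C; 9, −78 → 0 °C
Reagents that add atoms: dibromomethane, BrCBr
Why: Kowalski ester homologation: LiCHBr2 adds to the ester, the derived dibromo enolate undergoes bromine–lithium exchange and 1,2-shift of the prenyl group to give the ynolate, and the bulky silyl triflate captures it on oxygen as a stable triisopropylsilyl ynol ether.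

Step 5
Reactants: 7 racemic 3-methoxy-4-(3-methylbut-2-enyl)cyclobut-2-en-1-one; 12 triisopropyl[(5-methylhex-4-en-1-yn-1-yl)oxy]silane
Product: 17 3-methoxy-2,6-bis(3-methylbut-2-enyl)-5-(triisopropylsilyloxy)phenol, via vinylketene 13 (not isolated), via 4-vinylcyclobutenone 14 (not isolated), via dienylketene 15 (not isolated), via cyclohexadienone 16 (not isolated)
Conditions: 12 (1.3 equiv), degassed toluene, sealed tube, 80 °C then 110 °C
Reagents that add atoms: none
Why: Thermal four-electron conrotatory opening of 7 gives methoxy vinylketene 13, whose ketene C=C adds the electron-rich siloxyalkyne in a regiospecific [2+2] to give 14; this reopens to dienylketene 15, which closes to 16 and enolises to the phenol. The sequence is the Danheiser benzannulation of cyclobutenones with heteroatom-substituted alkynes, for which siloxyalkynes and 3-oxygenated cyclobutenones are established partners. The benzene ring is closed by a thermally allowed disrotatory six-electron electrocyclisation of 15 that joins the ketene carbon (target C3) to the prenyl-bearing terminus (target C2), after the [2+2] has made C3–C4 and C5–C6. No stereocentre is created, and the one in racemic 7 becomes aromatic C2. The one selectivity needed is regiochemical: the OTIPS-polarised alkyne bonds through its nucleophilic prenyl-bearing carbon to the electrophilic ketene carbonyl carbon, which puts OTIPS meta and hydrogen para to the new hydroxyl. The isolated prenyl alkenes are much poorer ketenophiles than the ynol ether.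

Step 6
Reactants: 17 3-methoxy-2,6-bis(3-methylbut-2-enyl)-5-(triisopropylsilyloxy)phenol
Product: 18 5-methoxy-2,4-bis(3-methylbut-2-enyl)benzene-1,3-diol
Conditions: Bu4NF, AcOH, THF, 0 °C, under argon
Reagents that add atoms: none
Why: Fluoride-mediated silyl ether cleavage is fast for aryl silyl ethers, and the acetic acid buffer keeps the electron-rich resorcinol from standing as an oxidisable phenoxide.

Step 7
Reactants: 18 5-methoxy-2,4-bis(3-methylbut-2-enyl)benzene-1,3-diol
Product: 19 1-methoxy-3,5-bis(methoxymethoxy)-2,4-bis(3-methylbut-2-enyl)benzene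
Conditions: NaH (2.5 equiv), MOMCl (2.5 equiv), DMF, 0 → 20 °C
Reagents that add atoms: chloromethyl methyl ether, COCCl
Why: Williamson-type O-alkylation of both sodium phenoxides by the small, hard chloromethyl ether should give the bis-acetal, including at the hydroxyl flanked by two prenyl groups.

Step 8
Reactants: 19 1-methoxy-3,5-bis(methoxymethoxy)-2,4-bis(3-methylbut-2-enyl)benzene; 20 N-methoxy-N-methylbenzamide
Product: 23 [2-methoxy-4,6-bis(methoxymethoxy)-3,5-bis(3-methylbut-2-enyl)phenyl](phenyl)methanone, via aryllithium 21 (not isolated), via lithium hemiaminal adduct 22 (not isolated)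
Conditions: n-BuLi, TMEDA, THF, 0 °C; 20, −78 → 20 °C; H2O
Reagents that add atoms: none
Why: Directed ortho-metalation removes the only ring hydrogen, which lies between the OMOM and OMe directing groups, and the aryllithium adds once to the Weinreb amide because the chelated tetrahedral adduct survives until the quench (Weinreb ketone synthesis).

Step 9
Reactants: 23 [2-methoxy-4,6-bis(methoxymethoxy)-3,5-bis(3-methylbut-2-enyl)phenyl](phenyl)methanone
Product: 24 [2,4-dihydroxy-6-methoxy-3,5-bis(3-methylbut-2-enyl)phenyl](phenyl)methanone (target CNP0384995.0)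
Conditions: 3 M aq. HCl, MeOH, 20 → 40 °C, monitored and stopped at full conversion
Reagents that add atoms: none
Why: Acid-catalysed acetal exchange with methanol removes both MOM groups as dimethoxymethane under dilute, mild conditions of the kind routinely applied to ortho-prenylated phenols, the C5 acetal being assisted by hydrogen bonding to the ketone.

Compound list
1 | chloroacetaldehyde dimethyl acetal (2-chloro-1,1-dimethoxyethane) | COC(CCl)OC | starting material
2 | sodium methoxyacetylide (in situ) | COC#C[Na] | intermediate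
3 | methoxyacetylene (methoxyethyne) | COC#C | intermediate
4 | 5-methylhex-4-enoic acid | CC(C)=CCCC(=O)O | starting material
5 | 5-methylhex-4-enoyl chloride | CC(C)=CCCC(=O)Cl | intermediate
6 | prenylketene, 5-methylhexa-1,4-dien-1-one (in situ) | CC(C)=CCC=C=O | intermediate
7 | racemic 3-methoxy-4-(3-methylbut-2-enyl)cyclobut-2-en-1-one | COC1=CC(=O)C1CC=C(C)C | intermediate
8 | ethyl 4-methylpent-3-enoate | CCOC(=O)CC=C(C)C | starting material
9 | triisopropylsilyl trifluoromethanesulfonate | CC(C)[Si](OS(=O)(=O)C(F)(F)F)(C(C)C)C(C)C | starting material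
10 | lithium 1,1-dibromo-5-methylhexa-1,4-dien-2-olate (in situ) | [Li]OC(CC=C(C)C)=C(Br)Br | intermediate
11 | lithium 5-methylhex-4-en-1-yn-1-olate (in situ) | [Li]OC#CCC=C(C)C | intermediate
12 | triisopropyl[(5-methylhex-4-en-1-yn-1-yl)oxy]silane | CC(C)=CCC#CO[Si](C(C)C)(C(C)C)C(C)C | intermediate
13 | (3Z)-3-methoxy-7-methylocta-1,3,6-trien-1-one, vinylketene (in situ) | O=C=C/C(OC)=C/CC=C(C)C | intermediate
14 | racemic 4-[(1Z)-1-methoxy-5-methylhexa-1,4-dien-1-yl]-2-(3-methylbut-2-enyl)-3-(triisopropylsilyloxy)cyclobut-2-en-1-one (in situ) | O=C1C(CC=C(C)C)=C(O[Si](C(C)C)(C(C)C)C(C)C)C1/C(OC)=C/CC=C(C)C | intermediate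
15 | (3E,5Z)-5-methoxy-9-methyl-2-(3-methylbut-2-enyl)-3-(triisopropylsilyloxy)deca-1,3,5,8-tetraen-1-one, dienylketene (in situ) | O=C=C(CC=C(C)C)/C(O[Si](C(C)C)(C(C)C)C(C)C)=C\C(OC)=C\CC=C(C)C | intermediate
16 | racemic 5-methoxy-2,6-bis(3-methylbut-2-enyl)-3-(triisopropylsilyloxy)cyclohexa-2,4-dien-1-one (in situ) | O=C1C(CC=C(C)C)=C(O[Si](C(C)C)(C(C)C)C(C)C)C=C(OC)C1CC=C(C)C | intermediate
17 | 3-methoxy-2,6-bis(3-methylbut-2-enyl)-5-(triisopropylsilyloxy)phenol | COc1cc(O[Si](C(C)C)(C(C)C)C(C)C)c(CC=C(C)C)c(O)c1CC=C(C)C | intermediate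
18 | 5-methoxy-2,4-bis(3-methylbut-2-enyl)benzene-1,3-diol | COc1cc(O)c(CC=C(C)C)c(O)c1CC=C(C)C | intermediate
19 | 1-methoxy-3,5-bis(methoxymethoxy)-2,4-bis(3-methylbut-2-enyl)benzene | COCOc1cc(OC)c(CC=C(C)C)c(OCOC)c1CC=C(C)C | intermediate
20 | N-methoxy-N-methylbenzamide | CON(C)C(=O)c1ccccc1 | starting material
21 | [2-methoxy-4,6-bis(methoxymethoxy)-3,5-bis(3-methylbut-2-enyl)phenyl]lithium (in situ) | [Li]c1c(OC)c(CC=C(C)C)c(OCOC)c(CC=C(C)C)c1OCOC | intermediate
22 | racemic lithium [methoxy(methyl)amino][2-methoxy-4,6-bis(methoxymethoxy)-3,5-bis(3-methylbut-2-enyl)phenyl](phenyl)methanolate (in situ) | [Li]OC(N(C)OC)(c1ccccc1)c1c(OC)c(CC=C(C)C)c(OCOC)c(CC=C(C)C)c1OCOC | intermediate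
23 | [2-methoxy-4,6-bis(methoxymethoxy)-3,5-bis(3-methylbut-2-enyl)phenyl](phenyl)methanone | COCOc1c(CC=C(C)C)c(OCOC)c(CC=C(C)C)c(OC)c1C(=O)c1ccccc1 | intermediate
24 | [2,4-dihydroxy-6-methoxy-3,5-bis(3-methylbut-2-enyl)phenyl](phenyl)methanone | COc1c(CC=C(C)C)c(O)c(CC=C(C)C)c(O)c1C(=O)c1ccccc1 | target

Total step count: 9. Longest linear sequence: 7 steps (steps 1, 3, 5, 6, 7, 8, 9; the branch through steps 2, 3, 5–9 is equally long).

Steps most likely to fail

Step 5. The donor-stabilised cyclobutenone may open too slowly, so that the vinylketene dimerises or is intercepted by the product phenol before it meets the alkyne. The fallback exchanges the roles of the two oxygens between the partners. It sets out from acid chloride 5, siloxyalkyne 12 and methoxyacetylene 3 and comes back at diol 18. Acid chloride 5 is dehydrochlorinated with Et3N in Et2O at 0 → 20 °C in the presence of 12. Ketene 6 then adds to the siloxyalkyne to give racemic 2,4-bis(3-methylbut-2-enyl)-3-(triisopropylsilyloxy)cyclobut-2-en-1-one F1, a 3-siloxycyclobutenone of a class known to ring-open readily. Heating F1 with excess 3 in toluene in a sealed tube at 80–110 °C should give, by the same cascade, 5-methoxy-2,4-bis(3-methylbut-2-enyl)-3-(triisopropylsilyloxy)phenol F2, the isomer of 17 with the silyl group on the other oxygen. Desilylation with Bu4NF/AcOH then gives 18. This detour also bypasses cyclobutenone 7 should step 3 underperform.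

Step 4. The β,γ-unsaturated ester may be deprotonated at its doubly activated α-position by LiCHBr2 or the amide bases, with enolate formation and alkene migration in place of carbonyl addition. The fallback replaces ester homologation by acetylide oxidation. It sets out from ester 8 and comes back at ynolate 11, which is silylated with 9 to give 12 as before. Reduction of 8 with i-Bu2AlH in CH2Cl2 at −78 °C gives 4-methylpent-3-enal F3. Corey–Fuchs olefination with CBr4/PPh3 at 0 °C gives 1,1-dibromo-5-methylhexa-1,4-diene F4. Two equivalents of n-BuLi in THF at −78 °C convert F4 into (5-methylhex-4-en-1-yn-1-yl)lithium F5. Oxidation of F5 with t-BuOOLi (from t-BuOOH and LiN(SiMe3)2) at −78 → 0 °C gives 11.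

Step 9. A freed phenol may add to the neighbouring prenyl alkene under acid (chroman formation) before the hindered second acetal is cleaved. The fallback uses fluoride-labile instead of acid-labile acetals. It sets out from diol 18 and comes back at target 24. Treatment of 18 with NaH and 2-(trimethylsilyl)ethoxymethyl chloride in DMF gives 1-methoxy-2,4-bis(3-methylbut-2-enyl)-3,5-bis{[2-(trimethylsilyl)ethoxy]methoxy}benzene F6. Lithiation with n-BuLi/TMEDA in THF at 0 °C gives [2-methoxy-3,5-bis(3-methylbut-2-enyl)-4,6-bis{[2-(trimethylsilyl)ethoxy]methoxy}phenyl]lithium F7. Addition of F7 to Weinreb amide 20 gives [2-methoxy-3,5-bis(3-methylbut-2-enyl)-4,6-bis{[2-(trimethylsilyl)ethoxy]methoxy}phenyl](phenyl)methanone F8. Both acetals are then removed with Bu4NF in THF/DMPU at 60 °C under argon to give 24 without any acid.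

Further compounds
F1 | step 5 | racemic 2,4-bis(3-methylbut-2-enyl)-3-(triisopropylsilyloxy)cyclobut-2-en-1-one | CC(C)=CCC1C(=O)C(CC=C(C)C)=C1O[Si](C(C)C)(C(C)C)C(C)C
F2 | step 5 | 5-methoxy-2,4-bis(3-methylbut-2-enyl)-3-(triisopropylsilyloxy)phenol | COc1cc(O)c(CC=C(C)C)c(O[Si](C(C)C)(C(C)C)C(C)C)c1CC=C(C)C
F3 | step 4 | 4-methylpent-3-enal | CC(C)=CCC=O
F4 | step 4 | 1,1-dibromo-5-methylhexa-1,4-diene | CC(C)=CCC=C(Br)Br
F5 | step 4 | (5-methylhex-4-en-1-yn-1-yl)lithium | [Li]C#CCC=C(C)C
F6 | step 9 | 1-methoxy-2,4-bis(3-methylbut-2-enyl)-3,5-bis{[2-(trimethylsilyl)ethoxy]methoxy}benzene | COc1cc(OCOCC[Si](C)(C)C)c(CC=C(C)C)c(OCOCC[Si](C)(C)C)c1CC=C(C)C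
F7 | step 9 | [2-methoxy-3,5-bis(3-methylbut-2-enyl)-4,6-bis{[2-(trimethylsilyl)ethoxy]methoxy}phenyl]lithium | [Li]c1c(OC)c(CC=C(C)C)c(OCOCC[Si](C)(C)C)c(CC=C(C)C)c1OCOCC[Si](C)(C)C
F8 | step 9 | [2-methoxy-3,5-bis(3-methylbut-2-enyl)-4,6-bis{[2-(trimethylsilyl)ethoxy]methoxy}phenyl](phenyl)methanone | COc1c(CC=C(C)C)c(OCOCC[Si](C)(C)C)c(CC=C(C)C)c(OCOCC[Si](C)(C)C)c1C(=O)c1ccccc1
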